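(All runs come from a simulation with constants of no real substance; scatter was added.)

The constants are hidden, so you start from what the three earlier runs show.

| flask | electrophile | nucleophile | free base | temperature | remark | time |
|---|---|---|---|---|---|---|
| east | 0.021 M | 1.2 equiv | 2 equiv | 65 °C | run made earlier |  |
| north-west | 0.021 M | 0.60 equiv | 2 equiv | 76 °C | run made earlier |  |
| south-east | 0.021 M | 0.90 equiv | 2 equiv | 65 °C | run made earlier |  |
| autumn | 0.021 M | 1.20 equiv | 2.00 equiv | 70 °C | everything together at the start | 20 h |
| summer | 0.021 M (fed, over 15 h) | 1.20 equiv | 2.00 equiv | 70 °C | all else is in the flask from the start; the feed brings no volume worth counting | 20 h |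
| midnight | 0.021 M | 1.20 equiv (fed, over 15 h) | 2.00 equiv |  | the addition at 40 °C, then warmed to 70 °C; the feed brings no volume worth counting | 20 h |
| dawn | 0.021 M | 1.20 equiv (in portions, 5, over 15 h) | 2.00 equiv | 70 °C | first portion at the start, last at 15 h | 20 h |

| run | time / h | product / % | electrophile / % |
|---|---|---|---|
| east | 1.50 | 19.9 | 73.1 |
| east | 4.00 | 36.7 | 52.8 |
| east | 8.00 | 49.9 | 36.4 |
| east | 12.0 | 56.8 | 26.5 |
| north-west | 1.50 | 18.5 | 71.2 |
| north-west | 4.00 | 34.4 | 48.1 |
| north-west | 8.00 | 39.0 | 34.0 |
| north-west | 20.0 | 44.1 | 20.9 |
| south-east | 1.50 | 15.4 | 76.1 |
| south-east | 4.00 | 30.1 | 59.1 |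
| south-east | 8.00 | 42.2 | 42.7 |
| south-east | 20.0 | 51.9 | 25.5 |

(each reading ± 1 percentage point)

- amounts and yields of acid set free count idle adduct too
- reactions considered so far: electrophile + nucleophile -> acid set free + product; nucleophile + acid set free <-> protonated nucleophile; acid set free + free base <-> salt of the base; electrophile + acid set free <-> idle adduct

1. the flask that comes out highest in amount of product, in percent of the electrophile charged, or "all alike" when all lie within 1.5 percentage points (autumn / summer / midnight / dawn / all alike)
2. product at the end, in percent of the electrophile charged, autumn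
3. product at the end, in percent of the electrophile charged, summer
4. product at the end, in percent of the electrophile charged, midnight
5. product at the end, in percent of the electrophile charged, dawn

Here is my reckoning, from the fastest step to the slowest.

1. Acid capture. Each product frees one acid. In the east run the gap in the balance, read as idle adduct, stands at 0.352 per product at 1.50 h and 0.294 at 12.0 h. So I take the acid as placed as fast as it forms, on the electrophile or on the nucleophile, and I count the free base as a bystander.

2. The rule. Acid that misses the electrophile costs a second nucleophile, so the nucleophile spent per product is two minus idle adduct over product. The last east reading gives 1.71; carry this nucleophile price.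

3. The rate. It follows free nucleophile, not the charge. By this price the east run keeps 19.3% of its nucleophile at 12.0 h, less than the 52.7% that plain consumption leaves. Watch this amount, and the balance gap.

4. The coupling. The first east reading corresponds to a whole charge of product in 7.54 h. Summer's feed of 15 h lasts twice that, so I expect summer's electrophile to stay dilute while it is fed, and 5.00 h remain afterwards. This time was read at 65 °C and summer stands at 70 °C; I do not carry it to midnight's feed at 40 °C.

5. The end. At this price the charge of 1.20 equiv pays for 70.3% of product, less than the whole electrophile, so the nucleophile acts as the limiting reagent. Expect autumn highest, and short of that amount at 20 h.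

The forecast names autumn: autumn 66%, summer 60%, midnight 50%, dawn 57%. Of summer it says “late electrophile has little time and acid sits on the nucleophile”.

The flask gives autumn 65.5%, above summer 59.5%, midnight 51.0% and dawn 58.2%.

    electrophile + nucleophile → acid set free + product (k = 0.194 M⁻¹ min⁻¹, Ea = 72.0 kJ mol⁻¹)
    nucleophile + acid set free ⇌ protonated nucleophile, settled at all times (K = 31000 M⁻¹, ΔH = −44.0 kJ mol⁻¹)
    acid set free + free base ⇌ salt of the base, settled at all times (K = 33.8 M⁻¹, ΔH = −21.0 kJ mol⁻¹)
    electrophile + acid set free ⇌ idle adduct, settled at all times (K = 13000 M⁻¹, ΔH = −19.0 kJ mol⁻¹)
    (constants at 70 °C)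

At 20.0 h autumn still holds 13.4% of its electrophile, beside 9.54% of its nucleophile and 0.00904 M of protonated nucleophile. Autumn has paid 1.66 nucleophile per product, against the 1.71 carried. In the neighbour of midnight with 0.720 equiv of nucleophile, the rule gives a price of 1.50. The nucleophile it spent then buys 35.1% of product, and that flask stands at 35.3%.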